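**Retrosynthetic overview**
1. 19 ⇒ 15: the last C–O bond made is the C6 tiglate, with C7–OH masked only in the flask. 15 ⇒ 14 ⇒ 13 by acetonide hydrolysis and isopropenyl → isopropyl hydrogenation.
2. 13 ⇒ 9: the C3 tiglate comes from Mitsunobu inversion of the 3α-allylic alcohol, and the C5 acetate from acylation in the same flask.
3. 9 ⇒ 8 (key step, ring A): the C3–C4 bond closes as in the cyclase step neryl/linalyl cation → α-terpinyl cation (geranyl C1 attacked by the C6=C7 olefin, proton loss to isopropenyl). It runs at the aldehyde level (neral → isopiperitenol type) on a chain that already carries O5, O6 and O7.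
4. 8 ⇒ 7 ⇒ 6 ⇒ 3: the (Z)-enal is stored as a lactol, and its geometry comes from a temporary pyranone ring B made with Ph3P=C=C=O. 3 ⇒ 1 + 2 by an anti-selective proline aldol that sets C5 and C6.
5. Ring order: dioxane ring C (bought with 1) → ring B (step 2) → ring A (step 4, ring B opens in the same step) → ring C removed (step 7).

Assumption: p-menthane numbering is used for the ring (C1 bears C7H2OH, C4 bears the isopropyl group, β = face of the C4 substituent), and 1, 2, 4, 10, 11, 16 and (R)-proline are taken as catalogue chemicals.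

**Step 1**
Reactants: 1 2,2-dimethyl-1,3-dioxan-5-one; 2 3-methylbut-2-enal (prenal)
Product: 3 (4R)-4-[(1R)-1-hydroxy-3-methylbut-2-enyl]-2,2-dimethyl-1,3-dioxan-5-one (anti aldol)
Conditions: (R)-proline (30 mol%), 1 (2 equiv), slow addition of 2, DMF, 4 °C, 5 d
Reagents that add atoms: none
Why: Proline enamine aldol of the dihydroxyacetone acetonide: the ring-enforced E-enamine attacks the aldehyde through the acid-organised chair transition state, which gives the anti aldol (future cis C5/C6 diol), (R)-proline gives the (4R,1'R) enantiomer, and prenal can act only as acceptor at its carbonyl group.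

**Step 2**
Reactants: 3 anti aldol; 4 (triphenylphosphoranylidene)ketene
Product: 6 (8R,8aS)-2,2-dimethyl-8-(2-methylprop-1-enyl)-8,8a-dihydro-4H-pyrano[3,4-d][1,3]dioxin-6-one, via ester ylide 5 (not isolated)
Conditions: 4 (1.2 equiv), toluene, 60 → 90 °C
Reagents that add atoms: (triphenylphosphoranylidene)ketene 4, O=C=C=P(c1ccccc1)(c1ccccc1)c1ccccc1
Why: Domino O–H addition to the cumulated ylide followed by intramolecular Wittig olefination of the activated α,α'-dialkoxy ketone under neutral conditions, in which the six-membered ring forces the new carbonyl carbon cis to C4 of the chain (the neryl-type Z geometry) and neither stereocentre is touched.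

**Step 3**
Reactants: 6 bicyclic lactone
Product: 7 (8R,8aS)-2,2-dimethyl-8-(2-methylprop-1-enyl)-4,6,8,8a-tetrahydropyrano[3,4-d][1,3]dioxin-6-ol (both anomers)
Conditions: iBu2AlH (1.1 equiv), CH2Cl2, −78 °C; aq potassium sodium tartrate
Reagents that add atoms: none
Why: Partial 1,2-reduction of an unsaturated δ-lactone, which stops at the aluminium hemiacetal at −78 °C; the anomeric centre is lost again in step 4, so it need not be controlled.

**Step 4**
Reactants: 7 lactol
Product: 9 (3R,4S,5R,6S)-6,7-isopropylidenedioxy-p-mentha-1,8-diene-3,5-diol, via open-chain Z-hydroxyenal 8 (not isolated)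
Conditions: Me2AlCl (3 equiv), CH2Cl2, −78 → −20 °C; aq NaHCO3/potassium sodium tartrate
Reagents that add atoms: none
Why: Proposed new method: Me2AlCl deprotonates the lactol (CH4) and the aluminium lactolate opens to the more basic C5 alkoxide plus the conjugated (Z)-enal 8 (the same opening that causes over-reduction of lactones by iBu2AlH on warming); a further Me2AlCl activates the aldehyde and the trisubstituted olefin closes the C3–C4 bond by an intramolecular carbonyl-ene reaction with hydrogen loss from a methyl group to give the isopropenyl group; A1,3 strain with the Z-methyl keeps H5 in the olefin plane, so the aldehyde carbon adds anti to the bulky C5–O–Al group (4β-isopropenyl trans to 5α-O), and the chair-like transition state puts the new C3–O pseudo-equatorial (3α, trans to isopropenyl); the closest known reaction types are the Me2AlCl-promoted carbonyl-ene cyclisation of citronellal-type aldehydes and the acid-catalysed neral → isopiperitenol cyclisation.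

**Step 5**
Reactants: 9 diol; 10 tiglic acid; 11 acetic anhydride
Product: 13 (3S,4S,5R,6S)-5-acetoxy-6,7-isopropylidenedioxy-3-tigloyloxy-p-mentha-1,8-diene, via 3β-tiglate alcohol 12 (not isolated)
Conditions: PPh3 (1.8 equiv), DIAD (1.8 equiv), 10 (2 equiv), THF, 0 °C → rt; then 11, Et3N, DMAP, rt
Reagents that add atoms: tiglic acid 10, C/C=C(\C)C(=O)O; acetic anhydride 11, CC(=O)OC(C)=O
Why: Mitsunobu esterification displaces only the allylic C3 oxyphosphonium ion by SN2 with clean inversion (3α-OH → 3β-tiglate, cis to the C4 group), the non-allylic C5–OH flanked by two branched carbons cannot be displaced, and it is then acetylated with retention by DMAP acyl transfer.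

**Step 6**
Reactants: 13 isopropenyl diester
Product: 14 (3S,4S,5R,6S)-5-acetoxy-6,7-isopropylidenedioxy-3-tigloyloxy-p-menth-1-ene
Conditions: H2 (1 atm), RhCl(PPh3)3 (5 mol%), toluene/EtOH 1:1, rt
Reagents that add atoms: none
Why: Homogeneous hydrogenation with RhCl(PPh3)3 selects by olefin substitution, so the 1,1-disubstituted isopropenyl group is saturated while the trisubstituted ring olefin and the trisubstituted conjugated tiglate stay (the carvone → carvotanacetone selectivity); no stereocentre is formed.

**Step 7**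
Reactants: 14 acetonide
Product: 15 (3S,4S,5R,6S)-5-acetoxy-3-tigloyloxy-p-menth-1-ene-6,7-diol
Conditions: AcOH/H2O 4:1, 35 °C
Reagents that add atoms: none
Why: Mild acid hydrolysis of a 1,3-dioxane acetonide, under which the esters survive and acetyl migration from O5 to the cis O6 is slow; all C–O bonds at stereocentres stay intact.

**Step 8**
Reactants: 15 diol; 16 tigloyl chloride
Product: 19 (3S,4S,5R,6S)-5-acetoxy-7-hydroxy-3,6-bis(tigloyloxy)-p-menth-1-ene, via TES ether 17 (not isolated), via TES ether ditiglate 18 (not isolated)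
Conditions: Et3SiCl (1.05 equiv), pyridine, CH2Cl2, −40 °C; then 16 (3 equiv), DMAP, 0 °C → rt; then 1 M aq HCl, THF, 0 °C
Reagents that add atoms: tigloyl chloride 16, C/C=C(\C)C(=O)Cl; chlorotriethylsilane, CC[Si](Cl)(CC)CC (its silicon stays only in 17 and 18)
Why: Transient silyl protection as used for nucleoside acylation: the primary allylic C7–OH is silylated far faster than the hindered C6–OH, DMAP-catalysed acylation then esterifies O6 with retention, and the primary TES ether is the only group cleaved by cold dilute acid.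

**Compound list**
1 | 2,2-dimethyl-1,3-dioxan-5-one | CC1(C)OCC(=O)CO1 | starting material
2 | 3-methylbut-2-enal (prenal) | CC(C)=CC=O | starting material
3 | (4R)-4-[(1R)-1-hydroxy-3-methylbut-2-enyl]-2,2-dimethyl-1,3-dioxan-5-one | O=C1COC(C)(C)O[C@@H]1[C@H](O)C=C(C)C | intermediate
4 | (triphenylphosphoranylidene)ketene | O=C=C=P(c1ccccc1)(c1ccccc1)c1ccccc1 | starting material
5 | (1R)-1-[(4R)-2,2-dimethyl-5-oxo-1,3-dioxan-4-yl]-3-methylbut-2-enyl (triphenylphosphoranylidene)acetate (ester ylide, not isolated) | O=C1COC(C)(C)O[C@@H]1[C@H](OC(=O)C=P(c1ccccc1)(c1ccccc1)c1ccccc1)C=C(C)C | intermediate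
6 | (8R,8aS)-2,2-dimethyl-8-(2-methylprop-1-enyl)-8,8a-dihydro-4H-pyrano[3,4-d][1,3]dioxin-6-one | O=C1C=C2COC(C)(C)O[C@@H]2[C@@H](C=C(C)C)O1 | intermediate
7 | (8R,8aS)-2,2-dimethyl-8-(2-methylprop-1-enyl)-4,6,8,8a-tetrahydropyrano[3,4-d][1,3]dioxin-6-ol, both anomers | OC1C=C2COC(C)(C)O[C@@H]2[C@@H](C=C(C)C)O1 | intermediate
8 | (Z)-2-{(4S)-4-[(1R)-1-hydroxy-3-methylbut-2-enyl]-2,2-dimethyl-1,3-dioxan-5-ylidene}acetaldehyde, present as its aluminium alkoxide (not isolated) | O=C/C=C1/COC(C)(C)O[C@@H]1[C@H](O)C=C(C)C | intermediate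
9 | (3R,4S,5R,6S)-6,7-isopropylidenedioxy-p-mentha-1,8-diene-3,5-diol (3α-OH, 4β-isopropenyl, 5α-OH, 6α-O) | O[C@@H]1C=C2COC(C)(C)O[C@@H]2[C@H](O)[C@H]1C(C)=C | intermediate
10 | tiglic acid, (E)-2-methylbut-2-enoic acid | C/C=C(\C)C(=O)O | starting material
11 | acetic anhydride | CC(=O)OC(C)=O | starting material
12 | (3S,4R,5R,6S)-6,7-isopropylidenedioxy-3-tigloyloxy-p-mentha-1,8-dien-5-ol (not isolated) | C/C=C(\C)C(=O)O[C@H]1C=C2COC(C)(C)O[C@@H]2[C@H](O)[C@H]1C(C)=C | intermediate
13 | (3S,4S,5R,6S)-5-acetoxy-6,7-isopropylidenedioxy-3-tigloyloxy-p-mentha-1,8-diene | C/C=C(\C)C(=O)O[C@H]1C=C2COC(C)(C)O[C@@H]2[C@H](OC(C)=O)[C@H]1C(C)=C | intermediate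
14 | (3S,4S,5R,6S)-5-acetoxy-6,7-isopropylidenedioxy-3-tigloyloxy-p-menth-1-ene | C/C=C(\C)C(=O)O[C@H]1C=C2COC(C)(C)O[C@@H]2[C@H](OC(C)=O)[C@H]1C(C)C | intermediate
15 | (3S,4S,5R,6S)-5-acetoxy-3-tigloyloxy-p-menth-1-ene-6,7-diol | C/C=C(\C)C(=O)O[C@H]1C=C(CO)[C@H](O)[C@H](OC(C)=O)[C@H]1C(C)C | intermediate
16 | tigloyl chloride, (E)-2-methylbut-2-enoyl chloride | C/C=C(\C)C(=O)Cl | starting material
17 | 7-O-triethylsilyl ether of 15 (not isolated) | C/C=C(\C)C(=O)O[C@H]1C=C(CO[Si](CC)(CC)CC)[C@H](O)[C@H](OC(C)=O)[C@H]1C(C)C | intermediate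
18 | 7-O-triethylsilyl ether of 19 (not isolated) | C/C=C(\C)C(=O)O[C@H]1C=C(CO[Si](CC)(CC)CC)[C@H](OC(=O)/C(C)=C/C)[C@H](OC(C)=O)[C@H]1C(C)C | intermediate
19 | (3S,4S,5R,6S)-5-acetoxy-7-hydroxy-3,6-bis(tigloyloxy)-p-menth-1-ene (3β-OTig, 4β-iPr, 5α-OAc, 6α-OTig) | C/C=C(\C)C(=O)O[C@H]1C=C(CO)[C@H](OC(=O)/C(C)=C/C)[C@H](OC(C)=O)[C@H]1C(C)C | target

**Step count and weakest steps**
Total step count: 8. Longest linear sequence: 8 (1 → 19).

Step 4 is the most likely to fail.
- **Risks:** The lactol may stay closed, or ionise to the pyranyl cation, which can be methylated or can eliminate to a dienal. A 1,5-hydride shift from C5–H to the activated aldehyde may compete. The fused dioxane could also erode the A1,3-controlled facial selectivity.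
- **Fallback:** It sets out from lactone 6 and comes back at 13. Excess iBu2AlH (CH2Cl2, −78 → 0 °C) reduces 6 to the (Z)-allylic diol F1. Et3SiCl/pyridine at −40 °C, followed by 11/DMAP in the same flask, gives the primary TES ether C5 acetate F2. Swern conditions ((COCl)2, DMSO, Et3N) oxidise the primary allylic TES ether directly to the open-chain (Z)-enal acetate F3, which cannot close to a lactol and has no alkoxide for a hydride shift. Me2AlCl then effects the same ene closure to the carbocyclic hydroxy acetate F4, and Mitsunobu esterification with 10 gives 13. This costs two more steps.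

Step 1 is the second weakest.
- **Risks:** Prenal is a weakly electrophilic conjugated acceptor, and with proline it can form a dienamine and self-condense.
- **Fallback:** It sets out from 1 and comes back at 3. Me3SiOTf/Et3N converts 1 into the silyl enol ether F5. F5 is then added to 2 in a Lewis-base-catalysed Mukaiyama aldol (SiCl4 activated by a chiral binaphthyldiamine bisphosphoramide, CH2Cl2, −78 °C), a system in which conjugated aldehydes are the best acceptors. Aqueous work-up gives 3.

Step 5 is the third weakest.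
- **Risks:** Mitsunobu inversion next to the branched C4 with a weak acid may give elimination, SN2' attack or ester formed with retention.
- **Fallback:** It sets out from 9 and comes back at 12. MnO2 (CH2Cl2) oxidises only the allylic alcohol to the β-hydroxy enone F6. Me4NBH(OAc)3 (MeCN/AcOH, −30 °C) binds to the 5α-OH and delivers hydride to the α face, giving the 3β,5α-diol F7. Acylation of the allylic 3β-OH with 16/pyridine at −20 °C gives 12, which is acetylated as in the main line.

**Further compounds**
F1 | step 4 | (Z)-2-{(4S)-4-[(1R)-1-hydroxy-3-methylbut-2-enyl]-2,2-dimethyl-1,3-dioxan-5-ylidene}ethanol | OC/C=C1/COC(C)(C)O[C@@H]1[C@H](O)C=C(C)C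
F2 | step 4 | primary triethylsilyl ether and secondary acetate of F1 | CC[Si](CC)(CC)OC/C=C1/COC(C)(C)O[C@@H]1[C@H](OC(C)=O)C=C(C)C
F3 | step 4 | (1R)-1-[(4S,5Z)-2,2-dimethyl-5-(2-oxoethylidene)-1,3-dioxan-4-yl]-3-methylbut-2-enyl acetate | O=C/C=C1/COC(C)(C)O[C@@H]1[C@H](OC(C)=O)C=C(C)C
F4 | step 4 | (3R,4S,5R,6S)-5-acetoxy-6,7-isopropylidenedioxy-p-mentha-1,8-dien-3-ol | O[C@@H]1C=C2COC(C)(C)O[C@@H]2[C@H](OC(C)=O)[C@H]1C(C)=C
F5 | step 1 | 2,2-dimethyl-5-(trimethylsilyloxy)-4H-1,3-dioxine | CC1(C)OCC(O[Si](C)(C)C)=CO1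
F6 | step 5 | 5α-hydroxy-4β-isopropenyl-6α,7-isopropylidenedioxy-p-menth-1-en-3-one | O=C1C=C2COC(C)(C)O[C@@H]2[C@H](O)[C@H]1C(C)=C
F7 | step 5 | (3S,4S,5R,6S)-6,7-isopropylidenedioxy-p-mentha-1,8-diene-3,5-diol (3β-epimer of 9) | O[C@H]1C=C2COC(C)(C)O[C@@H]2[C@H](O)[C@H]1C(C)=C
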